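Time was the axis I drew first. Against it I drew one curve, the excess in the product: left-handed product minus right-handed product over their sum, each as a fraction of the substrates charged.

the same everywhere: free catalyst 170 mM
- west: left-handed substrate 1 M; right-handed substrate 1 M; reagent 1.1 M; run made earlier
- east: left-handed substrate 1 M; right-handed substrate 1 M; reagent 1.7 M; run made earlier
- ash: left-handed substrate 1.0 M; right-handed substrate 1.0 M; reagent 2.20 M; time 40 min
- larch: left-handed substrate 1.0 M; right-handed substrate 1.0 M; reagent 2.20 M; time 60 min

- west (time / min: left-handed product / %, right-handed product / %): 3.00: 3.3, 0; 5.00: 3.8, 0.4; 8.00: 4.8, 0; 12.0: 4.9, 1.4; 15.0: 5.5, 1.6; 25.0: 4.9, 2.2; 40.0: 4.7, 2.7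
- east (time / min: left-handed product / %, right-handed product / %): 3.00: 5.1, 0.5; 5.00: 5.4, 1.0; 8.00: 6.9, 1.5; 12.0: 7.2, 1.1; 15.0: 7.8, 1.8; 25.0: 6.8, 3.2; 40.0: 6.2, 3.1

(scatter of a reading: 0.5 percentage points)

1. which of the two ends with the higher excess of left-handed product over right-handed product in the product ("neither" if they lie within 2 percentage points) (ash / larch / neither)
2. excess of left-handed product over right-handed product in the product at the end, ash
3. excess of left-handed product over right-handed product in the product at the end, larch

- free catalyst is single-handed; left-handed substrate and right-handed substrate are mirror images of each other, charged as a racemate, each of them at the stated concentration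
- the analysis behind the earlier runs scatters by 0.5 percentage points, standard deviation
- an excess is below zero if the other one leads

I pooled neighbouring readings of both runs, since one reading scatters too much. The curve read high, at 80.5% around 4.00 min, which I took for kinetic control by the single-handed free catalyst. By 13.5 min it had fallen to:

62.3%

The knee in the product came near 15.0 min: the sums of both runs added to 16.7% there and 16.7% at 40.0 min. From 13.5 min on I treated the curve as a first-order decay towards the thermodynamic level, zero for mirror images. Around 32.5 min it read:

33.7%

From these two readings came the excess-halving time, the time in which the excess in the product falls to a half of itself on this decay: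

21.5 min

By this reckoning the curve crossed 0.5 at 20.3 min. The two runs read 32.4% and 34.7% late on, so I carried the curve to the higher reagent unchanged:

ash: 26.5%

larch: 13.9%

I therefore expected ash ahead by 13 percentage points, beyond the margin. The forecast gave 2.7% for ash and 1.4% for larch, hence neither, reasoning that “the equilibrium is racemic, so the excess must relax towards zero”.

The flask gave 23.9% for ash and 11.6% for larch, so ash ended higher. At 40.0 min in ash, left-handed product was made at 0.462 of the rate at which it was used up, each step taken net. Over the 20.0 min that separate the reading of ash from that of larch, my halving time gave a factor 0.524, and the two results stood in the ratio 0.485, about a half.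

    left-handed product ⇌ right-handed product (k = 0.0220 min⁻¹)
    2 free catalyst → spent catalyst (k = 1.90 L mol⁻¹ min⁻¹)
    2 reagent → self-condensation product (k = 0.0190 L mol⁻¹ min⁻¹)
    left-handed substrate ⇌ right-handed substrate (k = 0.0560 min⁻¹)
    reagent + free catalyst + left-handed substrate → free catalyst + left-handed product (k = 0.250 L² mol⁻² min⁻¹)
    reagent + free catalyst + right-handed substrate → free catalyst + right-handed product (k = 0.00430 L² mol⁻² min⁻¹)

Take the neighbour of ash with 0.068 M of free catalyst, read at 40 min, which lies on the decay: carrying the curve over unchanged, the halving time gives 26.5% there. The simulation gives 26.1%.

All runs are calculated with made-up constants, and the scatter is random.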